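**Plan**
- Retrosynthesis: after removing the three acetates and restoring C1 (C=O from CH–OSi) and C2–C3 (CH2–CH2 from CH=CH), the hydroquinone ring is read as its ene-dione tautomer. The bonds C4–C4a and C1–C8a are then cut together (retro-[4+2]) to give p-benzoquinone and a (1E,3E)-1-aryl-4-silyloxybutadiene. The diene is cut at its C2=C3 bond and at the aryl–CH2 bond to give crotonaldehyde, an allyl group and 5-methoxy-1-naphthol.
- Enabling feature: the ring C1–C2–C3–C4–C4a–C8a is fused through C4a–C8a to a benzene ring carrying OH at C5 and C8, para to each other and flanking the fusion bond. That ring is p-benzoquinone in reduced form, C4a=C8a is its dienophilic double bond, and C1(O)–C2–C3–C4(aryl) is a butadiene. The target is a constitutional isomer of that cycloadduct.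
- Forward order: the naphthalene is bought; the four-carbon chain is joined by Stille allylation and cross-metathesis; the dienol ether is made; the [4+2] closes the last ring; tautomerization turns the partly saturated quinone ring into the hydroquinone; alkene saturation, carbinol oxidation and deacetylation finish.
- Stereochemistry: the single stereocentre (C4, R) is set in the cycloaddition by a chiral oxazaborolidinium catalyst together with endo selectivity. The three other centres formed there are erased (C4a and C8a on aromatization, C1 on oxidation).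

Key step: step 6

Remark: 5-methoxynaphthalen-1-ol is taken as purchasable, and the catalyst in step 6 is defined as the enantiomer that gives the drawn configuration; the sense is to be confirmed on adduct 13.

**Route**

Step 1
Reactants: 1 5-methoxynaphthalen-1-ol; 2 N-bromosuccinimide
Product: 3 4-bromo-5-methoxynaphthalen-1-ol
Conditions: NBS (1.0 equiv), MeCN, −20 → 0 °C, dark
Reagents that add atoms: N-bromosuccinimide, O=C1CCC(=O)N1Br
Why: Electrophilic aromatic bromination, in which the free hydroxyl is the strongest donor and in a polar aprotic solvent should direct bromine to its para position C-4 (peri to the methoxy group), with C-2 as the minor site.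

Step 2
Reactants: 3 4-bromo-5-methoxynaphthalen-1-ol; 4 acetic anhydride
Product: 5 4-bromo-5-methoxynaphthalen-1-yl acetate
Conditions: Ac2O, pyridine, DMAP (cat.), CH2Cl2, 0 °C → rt
Reagents that add atoms: acetic anhydride, CC(=O)OC(C)=O
Why: O-Acylation of the naphthol, which protects it, lowers the donor strength of the naphthalene for the later Lewis-acid and oxidation steps, and is removed at the end together with the hydroquinone acetates.

Step 3
Reactants: 5 4-bromo-5-methoxynaphthalen-1-yl acetate; 6 allyltributylstannane
Product: 7 5-methoxy-4-(prop-2-en-1-yl)naphthalen-1-yl acetate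
Conditions: allylSnBu3 (1.3 equiv), Pd(PPh3)4 (5 mol %), toluene, 100 °C
Reagents that add atoms: allyltributylstannane, C=CC[Sn](CCCC)(CCCC)CCCC
Why: Stille coupling of an aryl bromide with an allylstannane under neutral conditions, which should leave the aryl acetate intact and tolerate the peri methoxy group.

Step 4
Reactants: 7 5-methoxy-4-(prop-2-en-1-yl)naphthalen-1-yl acetate; 8 (E)-but-2-enal (crotonaldehyde)
Product: 9 5-methoxy-4-[(2E)-4-oxobut-2-en-1-yl]naphthalen-1-yl acetate
Conditions: crotonaldehyde (5 equiv), second-generation Hoveyda–Grubbs catalyst RuCl2(H2IMes)(=CH-C6H4-2-OiPr) (3 mol %), CH2Cl2, 40 °C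
Reagents that add atoms: (E)-but-2-enal, C/C=C/C=O
Why: Olefin cross-metathesis of a reactive terminal allylarene with an excess of an electron-poor enal, which should give the conjugated E-enal with loss of propene.

Step 5
Reactants: 9 5-methoxy-4-[(2E)-4-oxobut-2-en-1-yl]naphthalen-1-yl acetate; 10 tert-butyldimethylsilyl trifluoromethanesulfonate
Product: 11 4-[(1E,3E)-4-{[tert-butyl(dimethyl)silyl]oxy}buta-1,3-dien-1-yl]-5-methoxynaphthalen-1-yl acetate
Conditions: TBSOTf (1.2 equiv), Et3N (2 equiv), Et2O, 0 °C → rt
Reagents that add atoms: tert-butyldimethylsilyl trifluoromethanesulfonate, CC(C)(C)[Si](C)(C)OS(=O)(=O)C(F)(F)F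
Why: Vinylogous silyl enol ether formation, in which O-silylation of the s-trans enal and deprotonation at the benzylic gamma carbon should give the (1E) enol ether and, for steric reasons, the (3E) aryl alkene.

Step 6
Reactants: 11 4-[(1E,3E)-4-{[tert-butyl(dimethyl)silyl]oxy}buta-1,3-dien-1-yl]-5-methoxynaphthalen-1-yl acetate; 12 1,4-benzoquinone
Product: 13 4-[(1S,4R,4aS,8aS)-4-{[tert-butyl(dimethyl)silyl]oxy}-5,8-dioxo-1,4,4a,5,8,8a-hexahydronaphthalen-1-yl]-5-methoxynaphthalen-1-yl acetate (endo adduct, the four hydrogens on the new ring all cis)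
Conditions: 1,4-benzoquinone (1.5 equiv), oxazaborolidinium salt from 3,3-diphenyl-1-(o-tolyl)tetrahydro-1H,3H-pyrrolo[1,2-c][1,3,2]oxazaborole and HNTf2 (20 mol %, catalyst antipode giving the 1S,4R,4aS,8aS adduct), CH2Cl2, −78 °C; quench cold, use crude
Reagents that add atoms: 1,4-benzoquinone, O=C1C=CC(=O)C=C1
Why: The boron of the oxazaborolidinium ion binds one quinone carbonyl and lowers the LUMO of the adjacent C=C, which then takes up the electron-rich (1E,3E)-diene in a concerted but asynchronous [4+2] cycloaddition; the closest known reaction type is the catalytic enantioselective quinone Diels–Alder reaction of 1-oxygenated butadienes. The carbocyclic ring is closed intermolecularly by two new C–C bonds, diene C-1 and C-4 onto one quinone C=C, suprafacially on both partners, and the symmetry of the quinone leaves only one constitution possible. Four stereocentres form at once: the E,E geometry of the diene fixes silyloxy and aryl cis, endo overlap with the quinone carbonyls places both cis to the ring-fusion carbonyl carbons, and the catalyst, by screening one face of the bound enone unit, selects the enantiotopic face of the diene and so the configuration of the aryl-bearing carbon, the only centre that reaches the target. The step needs endo selectivity and one orientation of the diene relative to the bound carbonyl, since exo addition or the reversed orientation on the same quinone face would lead to the mirror image after aromatization; the strongly donating silyloxy group puts the larger HOMO coefficient on the aryl-bearing terminus, which bonds to the carbon beta to the coordinated carbonyl. The low temperature keeps the uncatalysed cycloaddition slow, and the acetate on the naphthol lowers the donor strength of the naphthalene so that electron transfer to or arylation of the activated quinone should not compete.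

Step 7
Reactants: 13 endo adduct; 4 acetic anhydride
Product: 15 4-[(1R,4R)-5,8-diacetoxy-4-{[tert-butyl(dimethyl)silyl]oxy}-1,4-dihydronaphthalen-1-yl]-5-methoxynaphthalen-1-yl acetate, via hydroquinone tautomer 14 (not isolated)
Conditions: Et3N (0.2 equiv), CH2Cl2, 0 °C; then Ac2O (3 equiv), Et3N, DMAP (cat.), 0 °C
Reagents that add atoms: acetic anhydride, CC(=O)OC(C)=O
Why: Amine-catalysed double enolization of the ene-dione, driven by aromatization, followed by acetylation of the air-sensitive hydroquinone; the centres at C-4a and C-8a vanish, those at C-1 and C-4 are untouched, and the silyloxy group is a poor leaving group so beta-elimination should not compete at 0 °C.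

Step 8
Reactants: 15 4-[(1R,4R)-5,8-diacetoxy-4-{[tert-butyl(dimethyl)silyl]oxy}-1,4-dihydronaphthalen-1-yl]-5-methoxynaphthalen-1-yl acetate
Product: 16 4-[(1R,4R)-5,8-diacetoxy-4-{[tert-butyl(dimethyl)silyl]oxy}-1,2,3,4-tetrahydronaphthalen-1-yl]-5-methoxynaphthalen-1-yl acetate
Conditions: 2-nitrobenzenesulfonyl hydrazide (excess), Et3N, CH2Cl2, rt
Reagents that add atoms: none
Why: Diimide reduction, a concerted syn transfer of H2 to the isolated cis ring alkene without metal or acid, so that double-bond migration towards C-4, hydrogenolysis of the benzylic C–O bond and loss of silanol should be avoided.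

Step 9
Reactants: 16 4-[(1R,4R)-5,8-diacetoxy-4-{[tert-butyl(dimethyl)silyl]oxy}-1,2,3,4-tetrahydronaphthalen-1-yl]-5-methoxynaphthalen-1-yl acetate
Product: 17 4-[(1R,4R)-5,8-diacetoxy-4-hydroxy-1,2,3,4-tetrahydronaphthalen-1-yl]-5-methoxynaphthalen-1-yl acetate
Conditions: HF·pyridine, pyridine, THF, 0 °C → rt
Reagents that add atoms: none
Why: Fluoride-mediated Si–O cleavage under buffered, weakly acidic conditions, which should spare the aryl acetates and avoid the alkoxide that would invite acetyl migration from the neighbouring aryl ester.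

Step 10
Reactants: 17 4-[(1R,4R)-5,8-diacetoxy-4-hydroxy-1,2,3,4-tetrahydronaphthalen-1-yl]-5-methoxynaphthalen-1-yl acetate
Product: 18 4-[(1R)-5,8-diacetoxy-4-oxo-1,2,3,4-tetrahydronaphthalen-1-yl]-5-methoxynaphthalen-1-yl acetate
Conditions: Dess–Martin periodinane (1.3 equiv), CH2Cl2, 0 °C → rt
Reagents that add atoms: none
Why: Dess–Martin oxidation of the secondary benzylic alcohol to the aryl ketone under near-neutral conditions; the carbinol centre vanishes and the remaining centre, which cannot be reached by enolization of the new ketone, is untouched.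

Step 11
Reactants: 18 4-[(1R)-5,8-diacetoxy-4-oxo-1,2,3,4-tetrahydronaphthalen-1-yl]-5-methoxynaphthalen-1-yl acetate
Product: 19 (4R)-5,8-dihydroxy-4-(4-hydroxy-8-methoxynaphthalen-1-yl)-3,4-dihydronaphthalen-1(2H)-one
Conditions: K2CO3, degassed MeOH, argon, 0 °C; then aq. NH4Cl
Reagents that add atoms: none
Why: Base-catalysed methanolysis (transesterification) of the three aryl acetates, run with exclusion of oxygen so that the free hydroquinone is not oxidized to a quinone whose quinone-methide tautomer would erode the benzylic centre.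

**Compound list**
1 | 5-methoxynaphthalen-1-ol | COc1cccc2c(O)cccc12 | starting material
2 | N-bromosuccinimide | O=C1CCC(=O)N1Br | starting material
3 | 4-bromo-5-methoxynaphthalen-1-ol | COc1cccc2c(O)ccc(Br)c12 | intermediate
4 | acetic anhydride | CC(=O)OC(C)=O | starting material
5 | 4-bromo-5-methoxynaphthalen-1-yl acetate | COc1cccc2c(OC(C)=O)ccc(Br)c12 | intermediate
6 | allyltributylstannane | C=CC[Sn](CCCC)(CCCC)CCCC | starting material
7 | 5-methoxy-4-(prop-2-en-1-yl)naphthalen-1-yl acetate | COc1cccc2c(OC(C)=O)ccc(CC=C)c12 | intermediate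
8 | (E)-but-2-enal (crotonaldehyde) | C/C=C/C=O | starting material
9 | 5-methoxy-4-[(2E)-4-oxobut-2-en-1-yl]naphthalen-1-yl acetate | COc1cccc2c(OC(C)=O)ccc(C/C=C/C=O)c12 | intermediate
10 | tert-butyldimethylsilyl trifluoromethanesulfonate | CC(C)(C)[Si](C)(C)OS(=O)(=O)C(F)(F)F | starting material
11 | 4-[(1E,3E)-4-{[tert-butyl(dimethyl)silyl]oxy}buta-1,3-dien-1-yl]-5-methoxynaphthalen-1-yl acetate | COc1cccc2c(OC(C)=O)ccc(/C=C/C=C/O[Si](C)(C)C(C)(C)C)c12 | intermediate
12 | 1,4-benzoquinone | O=C1C=CC(=O)C=C1 | starting material
13 | 4-[(1S,4R,4aS,8aS)-4-{[tert-butyl(dimethyl)silyl]oxy}-5,8-dioxo-1,4,4a,5,8,8a-hexahydronaphthalen-1-yl]-5-methoxynaphthalen-1-yl acetate (endo adduct, all-cis ring hydrogens) | COc1cccc2c(OC(C)=O)ccc([C@H]3C=C[C@@H](O[Si](C)(C)C(C)(C)C)[C@H]4C(=O)C=CC(=O)[C@H]43)c12 | intermediate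
14 | 4-[(1R,4R)-4-{[tert-butyl(dimethyl)silyl]oxy}-5,8-dihydroxy-1,4-dihydronaphthalen-1-yl]-5-methoxynaphthalen-1-yl acetate (hydroquinone tautomer, not isolated) | COc1cccc2c(OC(C)=O)ccc([C@H]3C=C[C@@H](O[Si](C)(C)C(C)(C)C)c4c(O)ccc(O)c43)c12 | intermediate
15 | 4-[(1R,4R)-5,8-diacetoxy-4-{[tert-butyl(dimethyl)silyl]oxy}-1,4-dihydronaphthalen-1-yl]-5-methoxynaphthalen-1-yl acetate (cis) | COc1cccc2c(OC(C)=O)ccc([C@H]3C=C[C@@H](O[Si](C)(C)C(C)(C)C)c4c(OC(C)=O)ccc(OC(C)=O)c43)c12 | intermediate
16 | 4-[(1R,4R)-5,8-diacetoxy-4-{[tert-butyl(dimethyl)silyl]oxy}-1,2,3,4-tetrahydronaphthalen-1-yl]-5-methoxynaphthalen-1-yl acetate (cis) | COc1cccc2c(OC(C)=O)ccc([C@H]3CC[C@@H](O[Si](C)(C)C(C)(C)C)c4c(OC(C)=O)ccc(OC(C)=O)c43)c12 | intermediate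
17 | 4-[(1R,4R)-5,8-diacetoxy-4-hydroxy-1,2,3,4-tetrahydronaphthalen-1-yl]-5-methoxynaphthalen-1-yl acetate (cis) | COc1cccc2c(OC(C)=O)ccc([C@H]3CC[C@@H](O)c4c(OC(C)=O)ccc(OC(C)=O)c43)c12 | intermediate
18 | 4-[(1R)-5,8-diacetoxy-4-oxo-1,2,3,4-tetrahydronaphthalen-1-yl]-5-methoxynaphthalen-1-yl acetate | COc1cccc2c(OC(C)=O)ccc([C@H]3CCC(=O)c4c(OC(C)=O)ccc(OC(C)=O)c43)c12 | intermediate
19 | (4R)-5,8-dihydroxy-4-(4-hydroxy-8-methoxynaphthalen-1-yl)-3,4-dihydronaphthalen-1(2H)-one | COc1cccc2c(O)ccc([C@H]3CCC(=O)c4c(O)ccc(O)c43)c12 | target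

**Summary**
Total step count: 11. Longest linear sequence: 11 steps (from compound 1).

**Steps most likely to fail**

Step 6. Enantiofacial control may be eroded by the uncatalysed background cycloaddition or by exo addition, and the silyl dienol ether may be diverted into a stepwise Mukaiyama–Michael addition. The fallback gives up asymmetric catalysis for resolution and sets out from diene 11 and quinone 12. Without catalyst in toluene at 0–25 °C they should give the racemic endo adduct F1. The conditions of step 7 should convert it, by way of the racemic hydroquinone F2 (not isolated), into the racemic diacetate F3. Preparative chromatography on a chiral stationary phase (amylose tris(3,5-dimethylphenylcarbamate)) should then separate F3 into compound 15, where the fallback returns to the route, and the mirror-image diacetate F4.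

Step 7. The first-formed enolate may lose silanol by beta-elimination, with aromatization of the carbocycle to a naphthalene, in competition with the second proton shift. The fallback replaces tautomerization by an oxidation–reduction detour and sets out from adduct 13. Activated MnO2 in CH2Cl2 at 0 °C should dehydrogenate it to the dihydronaphthoquinone F5. Reductive acetylation of the crude quinone with zinc dust and Ac2O (Et3N cat., 0 °C) should then give compound 15, where it returns to the route.

Step 8. Hydrogen transfer to the hindered ring alkene may be too slow, and prolonged exposure may allow loss of silanol with aromatization or attack of the hydrazide on the aryl acetates. The fallback changes the order and uses a directing group, setting out from compound 15. Buffered HF·pyridine (THF, pyridine, 0 °C) should unveil the allylic carbinol F6, which is used at once. Hydroxyl-directed hydrogenation with [Ir(cod)(PCy3)(py)]PF6 under H2 (1 atm) in CH2Cl2 at 0 °C should then saturate the alkene and give compound 17, where it returns to the route ahead of step 10.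

**Further compounds**
F1 | step 6 | racemic endo adduct (13 and its mirror image) | COc1cccc2c(OC(C)=O)ccc([C@H]3C=C[C@@H](O[Si](C)(C)C(C)(C)C)[C@H]4C(=O)C=CC(=O)[C@H]43)c12.COc1cccc2c(OC(C)=O)ccc([C@@H]3C=C[C@H](O[Si](C)(C)C(C)(C)C)[C@@H]4C(=O)C=CC(=O)[C@@H]43)c12
F2 | step 6 | racemic hydroquinone (14 and its mirror image) | COc1cccc2c(OC(C)=O)ccc([C@H]3C=C[C@@H](O[Si](C)(C)C(C)(C)C)c4c(O)ccc(O)c43)c12.COc1cccc2c(OC(C)=O)ccc([C@@H]3C=C[C@H](O[Si](C)(C)C(C)(C)C)c4c(O)ccc(O)c43)c12
F3 | step 6 | racemic diacetate (15 and its mirror image) | COc1cccc2c(OC(C)=O)ccc([C@H]3C=C[C@@H](O[Si](C)(C)C(C)(C)C)c4c(OC(C)=O)ccc(OC(C)=O)c43)c12.COc1cccc2c(OC(C)=O)ccc([C@@H]3C=C[C@H](O[Si](C)(C)C(C)(C)C)c4c(OC(C)=O)ccc(OC(C)=O)c43)c12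
F4 | step 6 | 4-[(1S,4S)-5,8-diacetoxy-4-{[tert-butyl(dimethyl)silyl]oxy}-1,4-dihydronaphthalen-1-yl]-5-methoxynaphthalen-1-yl acetate (mirror-image diacetate) | COc1cccc2c(OC(C)=O)ccc([C@@H]3C=C[C@H](O[Si](C)(C)C(C)(C)C)c4c(OC(C)=O)ccc(OC(C)=O)c43)c12
F5 | step 7 | 4-[(1R,4R)-4-{[tert-butyl(dimethyl)silyl]oxy}-5,8-dioxo-1,4,5,8-tetrahydronaphthalen-1-yl]-5-methoxynaphthalen-1-yl acetate (dihydronaphthoquinone) | COc1cccc2c(OC(C)=O)ccc([C@H]3C=C[C@@H](O[Si](C)(C)C(C)(C)C)C4=C3C(=O)C=CC4=O)c12
F6 | step 8 | 4-[(1R,4R)-5,8-diacetoxy-4-hydroxy-1,4-dihydronaphthalen-1-yl]-5-methoxynaphthalen-1-yl acetate (allylic carbinol) | COc1cccc2c(OC(C)=O)ccc([C@H]3C=C[C@@H](O)c4c(OC(C)=O)ccc(OC(C)=O)c43)c12
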